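Ring A of the target, the tetramethylcyclohexenedione fused to the dihydropyran, is read as dimethylketene dimer plus acetate: C6′, C7′, C8′ and C8a′ (primed chromene numbering) with their four methyl groups come from 2,2,4,4-tetramethylcyclobutane-1,3-dione, C4a′ and C5′ from methyl acetate. In one flask the acetate enolate opens the strained four-membered ring and the released C6′ enolate closes ring A by Claisen acylation at C5′, forming the C5′–C6′ bond (ketone carbon to CMe2) of syncarpic acid. A Knoevenagel/hetero-Diels–Alder union with isovaleraldehyde and (−)-caryophyllene oxide then builds the spiro-dihydropyran; epoxide-to-enone editing and a catalyst-controlled reduction install the (3Z,5S)-allylic alcohol.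

Key step: step 1

Remark: terpene atoms carry caryophyllane numbers (C12 = methyl on C4, C13 = the former exocyclic methylene carbon); the pyran and ring A carry primed chromene numbers (O1′, C2′ = C8, C3′ = C13, C4′ with the isobutyl group, C4a′, C5′ ketone, C6′ CMe2, C7′ ketone, C8′ CMe2, C8a′). The atoms of 7 are labelled as they end up in 15; the mirror symmetry of 7 makes the two ways of doing so the same compound.

Step 1
Reactants: 1 2,2,4,4-tetramethylcyclobutane-1,3-dione; 2 methyl acetate
Product: 7 syncarpic acid (2,2,4,4-tetramethylcyclohexane-1,3,5-trione), via ester enolate 3 (not isolated), via cyclobutanolate 4 (not isolated), via keto ester enolate 5 (not isolated), via dienolate 6 (not isolated)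
Conditions: LiN(iPr)2 (1.0 equiv), 2 (1.05 equiv), THF, −78 °C; add 1, −78 → 0 °C; LiN(iPr)2 (1.2 equiv), −78 °C → rt; aq. HCl
Reagents that add atoms: none
Why: Enolate 3 adds to one carbonyl of 1 (aldol addition) and the strained alkoxide 4 fragments by retro-aldol C–C cleavage to the open-chain keto ester, which rests as the β-keto ester enolate 5; the second portion of LiN(iPr)2 removes the only remaining acidic proton (C6′–H of the isopropyl ketone) and the tetrasubstituted enolate carbon of 6 attacks the ester carbon C5′ and expels methoxide (intramolecular Claisen acylation). The closest known reaction types are the nucleophilic ring opening of dimethylketene dimer to 2,2,4-trimethyl-3-oxopentanoyl derivatives and the Dieckmann-type closure of 3,5-dioxo esters to cyclohexane-1,3,5-triones. Ring A closes in a favoured 6-(enolendo)-exo-trig mode and no stereocentre is formed. The step needs C- over O-acylation and a single addition to 1: the O-acylated enol lactone should be reopened by lithium methoxide whereas the C-acylated product is removed as the delocalised enolate of the β-triketone, and pre-forming 3 without excess amide at −78 °C keeps a second addition and amide attack on 1 away. The non-enolisable 2,2-dimethyl-1,3-diketone array should survive because the chain carries its charge on the C4a′–C8a′ enolate until acidification.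

Step 2
Reactants: 7 syncarpic acid; 8 isovaleraldehyde (3-methylbutanal); 9 (−)-caryophyllene oxide, (1R,4R,5R,9S)-4,5-epoxycaryophyll-8(13)-ene
Product: 11 (1R,4R,5R,8S,9S,4′S)-4,5-epoxy-4′-(2-methylpropyl)-6′,6′,8′,8′-tetramethyl-3′,4′-dihydrospiro[13-norcaryophyllane-8,2′-chromene]-5′,7′(6′H,8′H)-dione, via enetrione 10 (not isolated)
Conditions: 8 (1.5 equiv), ethylenediammonium diacetate (10 mol %), CH2Cl2, rt; then 9 (1.2 equiv), toluene, 90 °C
Reagents that add atoms: none
Why: Domino Knoevenagel condensation/inverse-electron-demand hetero-Diels–Alder reaction in which the electron-poor 1-oxadiene of 10 adds to the only alkene of 9 with oxygen bonding to the more substituted C8, approach to the exposed face of C8=C13 (syn to C10, away from the folded nine-membered ring) setting C8 as S and the orientation that places the C9 branch under the diene setting C4′ as S, so that the C4′ and C8 epimers are the expected co-products to be removed by chromatography while the near-neutral medium should leave the epoxide intact.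

Step 3
Reactants: 11 epoxy spiro adduct
Product: 12 (1R,5R,8S,9S,4′S)-5-hydroxy-4′-(2-methylpropyl)-6′,6′,8′,8′-tetramethyl-3′,4′-dihydrospiro[13-norcaryophyll-4(12)-ene-8,2′-chromene]-5′,7′(6′H,8′H)-dione
Conditions: diethylaluminium 2,2,6,6-tetramethylpiperidide (3 equiv, from lithium 2,2,6,6-tetramethylpiperidide and Et2AlCl), toluene, 0 °C; aq. potassium sodium tartrate
Reagents that add atoms: none
Why: Aluminium amide-mediated isomerisation of a trisubstituted epoxide to an allylic alcohol by syn-β-elimination within the O–Al–N–H array, expected to abstract a C12 methyl proton without touching the C5–O bond (5R retained) or the non-enolisable hindered ketones, and any 3-ene regioisomer from abstraction at C3 is carried on because steps 4 and 5 converge on 14.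

Step 4
Reactants: 12 exocyclic allylic alcohol
Product: 13 (1R,8S,9S,4′S)-4′-(2-methylpropyl)-6′,6′,8′,8′-tetramethyl-3′,4′-dihydrospiro[13-norcaryophyll-4(12)-ene-8,2′-chromene]-5,5′,7′(6′H,8′H)-trione
Conditions: Dess–Martin periodinane (1.3 equiv), CH2Cl2, 0 °C → rt
Reagents that add atoms: none
Why: Dess–Martin oxidation of the secondary allylic alcohol under mild non-basic conditions should give the α-methylene ketone without moving the double bond or disturbing the enol ether and the C8 and C4′ stereocentres.

Step 5
Reactants: 13 α-methylene ketone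
Product: 14 (1R,3Z,8S,9S,4′S)-4′-(2-methylpropyl)-6′,6′,8′,8′-tetramethyl-3′,4′-dihydrospiro[13-norcaryophyll-3-ene-8,2′-chromene]-5,5′,7′(6′H,8′H)-trione
Conditions: RhCl3·3H2O (5 mol %), EtOH, 75 °C
Reagents that add atoms: none
Why: Rhodium hydride-mediated alkene migration (hydrometalation of the exocyclic enone and β-hydride elimination towards C3) under thermodynamic control should deliver the conjugated trisubstituted endocyclic enone, whose cis (3Z) geometry is the stable one in the nine-membered ring, and no other migratable alkene remains because C8=C13 was consumed in step 2.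

Step 6
Reactants: 14 (3Z)-enone
Product: 15 Tomentodione P, (1R,3Z,5S,8S,9S,4′S)-5-hydroxy-4′-(2-methylpropyl)-6′,6′,8′,8′-tetramethyl-3′,4′-dihydrospiro[13-norcaryophyll-3-ene-8,2′-chromene]-5′,7′(6′H,8′H)-dione
Conditions: (R)-2-methyl-CBS-oxazaborolidine (20 mol %), catecholborane (1.5 equiv), toluene, −78 °C; H2O work-up
Reagents that add atoms: none
Why: Corey–Bakshi–Shibata reduction in which the (R)-oxazaborolidine treats the 2-methylalkenyl arm as the large substituent and delivers hydride to the face that gives the 5S carbinol by catalyst control, while the vinylogous ester carbonyl C5′ and the C7′ ketone flanked by two quaternary carbons are too deactivated and hindered to react at −78 °C.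

Compound list
1 | 2,2,4,4-tetramethylcyclobutane-1,3-dione (dimethylketene dimer) | CC1(C)C(=O)C(C)(C)C1=O | starting material
2 | methyl acetate | COC(C)=O | starting material
3 | lithium enolate of methyl acetate (formed in the flask) | [Li]OC(=C)OC | intermediate
4 | lithium 1-(2-methoxy-2-oxoethyl)-2,2,4,4-tetramethyl-3-oxocyclobutan-1-olate (formed in the flask) | COC(=O)CC1(O[Li])C(C)(C)C(=O)C1(C)C | intermediate
5 | lithium C2–C3 enolate of methyl 4,4,6-trimethyl-3,5-dioxoheptanoate (formed in the flask) | COC(=O)C=C(O[Li])C(C)(C)C(=O)C(C)C | intermediate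
6 | dilithium dienolate of methyl 4,4,6-trimethyl-3,5-dioxoheptanoate, C2=C3–OLi and C5(OLi)=C6 (formed in the flask) | COC(=O)C=C(O[Li])C(C)(C)C(O[Li])=C(C)C | intermediate
7 | syncarpic acid, 2,2,4,4-tetramethylcyclohexane-1,3,5-trione (drawn as triketone, enolised in solution) | CC1(C)C(=O)CC(=O)C(C)(C)C1=O | intermediate
8 | isovaleraldehyde (3-methylbutanal) | CC(C)CC=O | starting material
9 | (−)-caryophyllene oxide, (1R,4R,5R,9S)-4,5-epoxycaryophyll-8(13)-ene | C[C@@]12CC[C@@H]3[C@H](CC3(C)C)C(=C)CC[C@H]1O2 | starting material
10 | 2,2,4,4-tetramethyl-6-(3-methylbutylidene)cyclohexane-1,3,5-trione (formed in the flask) | CC(C)CC=C1C(=O)C(C)(C)C(=O)C(C)(C)C1=O | intermediate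
11 | (1R,4R,5R,8S,9S,4′S)-4,5-epoxy spiro adduct: C8 of the 13-norcaryophyllane unit is C2′ of a 4′-(2-methylpropyl)-6′,6′,8′,8′-tetramethyl-3′,4′-dihydro-2′H-chromene-5′,7′(6′H,8′H)-dione | C[C@@]12CC[C@@H]3[C@H](CC3(C)C)[C@]4(CC[C@H]1O2)C[C@H](CC(C)C)C1=C(O4)C(C)(C)C(=O)C(C)(C)C1=O | intermediate
12 | (1R,5R,8S,9S,4′S)-5-hydroxy-4-methylidene analogue of 11 (4(12)-ene, epoxide opened) | C=C1CC[C@@H]2[C@H](CC2(C)C)[C@]2(CC[C@H]1O)C[C@H](CC(C)C)C1=C(O2)C(C)(C)C(=O)C(C)(C)C1=O | intermediate
13 | (1R,8S,9S,4′S)-4-methylidene-5-ketone (4(12)-en-5-one) | C=C1CC[C@@H]2[C@H](CC2(C)C)[C@]2(CCC1=O)C[C@H](CC(C)C)C1=C(O2)C(C)(C)C(=O)C(C)(C)C1=O | intermediate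
14 | (1R,3Z,8S,9S,4′S)-4-methyl-3-en-5-one | C/C1=C/C[C@@H]2[C@H](CC2(C)C)[C@]2(CCC1=O)C[C@H](CC(C)C)C1=C(O2)C(C)(C)C(=O)C(C)(C)C1=O | intermediate
15 | Tomentodione P, (1R,3Z,5S,8S,9S,4′S)-5-hydroxy-3-ene | C/C1=C/C[C@@H]2[C@H](CC2(C)C)[C@]2(CC[C@@H]1O)C[C@H](CC(C)C)C1=C(O2)C(C)(C)C(=O)C(C)(C)C1=O | target

Total step count: 6. Longest linear sequence: 6 steps (1 → 7 → 11 → 12 → 13 → 14 → 15).

Steps most likely to fail

Step 2. The cycloaddition may show low facial and endo/exo discrimination, and the acidic trione may open the epoxide of 9 before the condensation has consumed it. Fallback: the order of events is changed. Starting from 9, the epoxide is first isomerised with diethylaluminium 2,2,6,6-tetramethylpiperidide to (1R,5R,9S)-caryophylla-4(12),8(13)-dien-5-ol F1. The Knoevenagel/hetero-Diels–Alder reaction of 7 and 8 is then run on this acid-stable dienol, whose C8=C13 methylene is the more electron-rich and less hindered of its two alkenes. This gives the allylic alcohol directly and returns to the route at 12.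

Step 5. The double-bond migration may be incomplete or unselective, or acid released from the rhodium salt may ionise the tertiary C8–O bond. Fallback: starting from 13, 1,4-hydrosilylation with Et3SiH catalysed by RhCl(PPh3)3 gives the regiodefined 5-triethylsilyl enol ether (4-ene) F2. Saegusa–Ito dehydrogenation with Pd(OAc)2 in MeCN then removes a C3 hydrogen by β-hydride elimination to give the endocyclic enone, returning to the route at 14.

Step 6. The facial bias of the folded nine-membered enone may override the catalyst, so that hydride is delivered to the wrong face. Fallback: starting from 14, Luche reduction (NaBH4, CeCl3·7H2O, MeOH) is allowed to follow substrate control to the 5R alcohol, the 5-epimer of tomentodione P F3. Mitsunobu esterification (4-nitrobenzoic acid, PPh3, diisopropyl azodicarboxylate) inverts C5 to give the 5S 4-nitrobenzoate F4, and methanolysis with K2CO3 in MeOH releases the alcohol, returning to the route at 15.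

Further compounds
F1 | step 2 | (1R,5R,9S)-caryophylla-4(12),8(13)-dien-5-ol | C=C1CC[C@@H]2[C@H](CC2(C)C)C(=C)CC[C@H]1O
F2 | step 5 | (1R,8S,9S,4′S)-5-(triethylsilyloxy)-4-ene analogue of 13 (silyl enol ether) | CC=1CC[C@@H]2[C@H](CC2(C)C)[C@]2(CCC=1O[Si](CC)(CC)CC)C[C@H](CC(C)C)C1=C(O2)C(C)(C)C(=O)C(C)(C)C1=O
F3 | step 6 | (1R,3Z,5R,8S,9S,4′S)-5-epimer of tomentodione P | C/C1=C/C[C@@H]2[C@H](CC2(C)C)[C@]2(CC[C@H]1O)C[C@H](CC(C)C)C1=C(O2)C(C)(C)C(=O)C(C)(C)C1=O
F4 | step 6 | (1R,3Z,5S,8S,9S,4′S)-5-O-(4-nitrobenzoyl) derivative of 15 | C/C1=C/C[C@@H]2[C@H](CC2(C)C)[C@]2(CC[C@@H]1OC(=O)c1ccc(cc1)[N+](=O)[O-])C[C@H](CC(C)C)C1=C(O2)C(C)(C)C(=O)C(C)(C)C1=O
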